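Of the constants in these flasks, the one I can have without any rate is a ratio of charges, free monomer over initiator, 288 in both dusk and dawn. I call it the charge ratio: the monomer units each chain gets if one initiator begins one chain and the whole charge ends in chains. The average length (the number-average degree of polymerisation) is then the charge ratio times the share of the charge in chains, divided by the share of initiator that has begun a chain, with dead chains counted like living ones.

| flask | free monomer | protic impurity | initiator | remark | time |
|---|---|---|---|---|---|
| birch | 0.046 M (fed, over 4.0 h) | 0.010 M | 0.16 mM | run made earlier; the fed solution adds 1.0 times the starting volume |  |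
| ash | 0.046 M (fed, over 4.0 h) | 0.013 M | 0.16 mM | run made earlier; the fed solution adds 1.0 times the starting volume |  |
| maple | 0.046 M (fed, over 4.0 h) | 0.020 M | 0.16 mM | run made earlier; the fed solution adds 1.0 times the starting volume |  |
| dusk | 0.046 M (fed, over 4.0 h) | 0.0230 M | 0.16 mM | the fed solution adds 1.0 times the starting volume | 40 h |
| dawn | 0.046 M (fed, over 4.0 h) | 0.00800 M | 0.16 mM | the fed solution adds 1.0 times the starting volume | 40 h |

| run | time / h | monomer in chains / % | free monomer / % |
|---|---|---|---|
| birch | 2.00 | 0 | 47.1 |
| birch | 5.00 | 1.3 | 89.8 |
| birch | 10.0 | 5.2 | 77.8 |
| birch | 15.0 | 9.3 | 71.8 |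
| birch | 20.0 | 12.2 | 67.1 |
| ash | 4.00 | 0.1 | 88.2 |
| ash | 8.00 | 3.6 | 78.1 |
| ash | 12.0 | 6.1 | 70.9 |
| ash | 15.0 | 8.8 | 67.0 |
| ash | 20.0 | 11.8 | 61.7 |
| maple | 1.50 | 0 | 34.4 |
| maple | 3.00 | 0.2 | 64.8 |
| maple | 6.00 | 2.3 | 75.7 |
| maple | 10.0 | 4.0 | 64.8 |
| maple | 20.0 | 9.8 | 51.4 |

(scatter of a reading: 0.5 percentage points)

- which of the two ends with the longer chains by the average number of monomer units in a chain (chains begun, living or dead) ("neither" if they lie within 10%) (dusk / dawn / neither)
- average number of monomer units in a chain (chains begun, living or dead) at the end, dusk
- average number of monomer units in a chain (chains begun, living or dead) at the end, dawn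

- charges are per starting volume, the dose included; the dosed solution carries all of it
- the average divides the monomer in chains by the number of chains begun, living and dead together
- the earlier runs do not show the number of chains; that part of a forecast is a guess
- percentages count the whole charge, also what has not yet gone in

So I draw the share in chains from the earlier runs. It starts flat: ash shows 0.1% at 4.00 h, when its feed ends. After this knee it climbs: birch gains 11 percentage points between 5.00 h and 20.0 h, and dividing by the mean free monomer of those readings gives a pseudo-first-order rate of 0.00926 h⁻¹, a reading whose time, 108 h, is longer than the 40 h asked, so I expect the curve to be still rising at the end.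

The level it runs towards comes from the missing monomer: maple at 20.0 h has lost 38.8% of its charge outside chains, approaching its impurity share of 43.5%. I therefore take the impurity to remove monomer one for one, which leaves 50.0% of the charge in dusk and 82.6% in dawn. Rising towards those levels from 4.0 h to 40 h gives 14.2% in chains for dusk and 23.4% for dawn. If each initiator begins a chain, which the earlier runs do not show, my lengths are 40.9 and 67.4.

The forecast also names dawn, with 49 for dusk and 72 for dawn, and its numbers stand above mine; its step to length reads “Assuming one chain per initiator”.

The flask gives dawn, with 44.2 for dusk and 64.2 for dawn, so the forecast is right within its tolerance.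

    2 living end → dead end (k = 0.100 L mol⁻¹ s⁻¹)
    protic impurity + free monomer → quenched substrate (k = 0.00230 L mol⁻¹ s⁻¹)
    free monomer + initiator → living end + monomer in chains (k = 0.00230 L mol⁻¹ s⁻¹)
    free monomer + living end → monomer in chains + living end, rate k4*[living end]*[free monomer] (k = 0.0530 L mol⁻¹ s⁻¹)

In dusk at 40.0 h, 15.0% stands in chains and 2.4% of the initiator remains, so the charge ratio gives 44.3. A neighbouring flask, dusk with 6.4 × 10⁻⁴ M of initiator, has a charge ratio of 71.9; with 30.0% in chains and 5.0% of its initiator left, the rule gives 22.7, and the simulation gives 22.7. Dusk has not come to rest at the asked time, with 36.2% free monomer remaining. After 400 h, free monomer is down to 19.1% and monomer in chains is up to 30.9%, which the charge ratio turns into 89.0 units, and the simulated length is 89.0.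

The numbers in the tables are calculated from invented constants; noise was put on by code.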